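**Retrosynthetic overview** (drimane numbering: C-1 carries the ester oxygen, C-4 the gem-dimethyl group, C-5/C-10 are the ring fusion, C-9 carries C-11, C-8 carries C-12)
- The target comes from its aryl silyl ether, made from a 1,7-bis(coumarate) 11,12-bis(triethylsilyl ether) by a one-pot Swern oxidation and loss of the C-7 ester, which gives the 7-ene-11,12-dial.
- That bis-ester comes from a 1β,7,11,12-tetraol, obtained by hydride reduction of dimethyl 1,7-dioxodrimane-11,12-dioate.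
- Key disconnection C-7–C-8 (closes ring B): intramolecular Stetter reaction, the C-7 aldehyde carbon adding as an acyl anion to C-8 of a fumarate.
- The Stetter substrate comes from the ring A enone, (1,3-dioxolan-2-ylmethyl)magnesium bromide (C-6, C-7) and dimethyl but-2-ynedioate (C-8, C-9, C-11, C-12) in one asymmetric conjugate addition with trans enolate trapping, which sets C-5 and C-10.
- Ring order: ring A is bought, ring B is closed in step 2; the p-coumaroyl unit enters late as its silyl ether.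

Assumption: the ligand enantiomer named in step 1 delivers the Grignard reagent to the enone face that gives the (S) centre drawn in 4; if the sense proves opposite, the mirror-image ligand is used and nothing else changes.

Step 1
Reactants: 1 enone 2,4,4-trimethylcyclohex-2-en-1-one; 2 (1,3-dioxolan-2-ylmethyl)magnesium bromide; 3 dimethyl but-2-ynedioate
Product: 6 keto aldehyde dimethyl (E)-2-[(1S,2S)-1,3,3-trimethyl-6-oxo-2-(2-oxoethyl)cyclohexyl]but-2-enedioate, via magnesium enolate 4 (not isolated), via dioxolane adduct 5 (not isolated)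
Conditions: CuBr·SMe2 (5 mol %), (R)-1-[(S)-2-(diphenylphosphino)ferrocenyl]ethyldicyclohexylphosphine (6 mol %), 2 (1.2 equiv, slow addition), t-BuOMe, −75 → −40 °C; then 3 (1.5 equiv), −78 °C; then 2 M HCl, THF, −78 → 23 °C
Reagents that add atoms: water, O
Why: Copper-catalysed asymmetric conjugate addition of a Grignard reagent (known for 2-methyl- and for 4,4-dimethylcyclohexenone) sets C-5, the enolate 4 then adds in Michael fashion to the alkyne on the face opposite the new C-5 substituent, which fixes the quaternary C-10 trans to it, and aqueous acid protonates the allenolate and hydrolyses the dioxolane.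

Step 2
Reactants: 6 keto aldehyde
Product: 7 dimethyl (1S,2S,4aS,8aS)-5,5,8a-trimethyl-3,8-dioxodecahydronaphthalene-1,2-dicarboxylate (dimethyl 1,7-dioxodrimane-11,12-dioate)
Conditions: 3-benzyl-5-(2-hydroxyethyl)-4-methylthiazolium chloride (20 mol %), Et3N (40 mol %), 1,4-dioxane, 70 °C
Reagents that add atoms: none
Why: Intramolecular Stetter reaction in which the carbene turns the C-7 aldehyde into an acyl anion equivalent that adds to C-8, the unsubstituted carbon of the tethered fumarate (intermolecular Stetter additions of aliphatic aldehydes to fumarates are classical), the two trans arms on ring A giving the trans-decalin, the C-9 ester enolate being protonated from the α face opposite the axial C-10 methyl (9β ester) and the C-8 β-keto ester centre settling with its ester equatorial.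

Step 3
Reactants: 7 diketo diester
Product: 8 (1R,4aS,6S,7R,8S,8aS)-7,8-bis(hydroxymethyl)-4,4,8a-trimethyldecahydronaphthalene-1,6-diol (1β,7β-drimane-1,7,11,12-tetraol)
Conditions: LiBH4 (6 equiv), THF–MeOH (20:1), 0 → 50 °C
Reagents that add atoms: none
Why: Borohydride reduction of both ketones and both esters, with hydride reaching C-1 along the axial path from the α face, away from the axial C-10 methyl and the C-9 substituent, to give the equatorial 1β alcohol, while the C-7 carbinol configuration does not matter because this oxygen is eliminated in step 7.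

Step 4
Reactants: 8 tetraol
Product: 9 (1R,4aS,6S,7R,8S,8aS)-4,4,8a-trimethyl-7,8-bis{[(triethylsilyl)oxy]methyl}decahydronaphthalene-1,6-diol
Conditions: Et3SiCl (2.2 equiv), imidazole, CH2Cl2–DMF, −40 → −20 °C
Reagents that add atoms: chlorotriethylsilane, CC[Si](Cl)(CC)CC
Why: Selective silylation, the two primary alcohols reacting far faster with a silyl chloride at low temperature than the secondary C-1 and C-7 alcohols.

Step 5
Reactants: 10 (E)-3-(4-hydroxyphenyl)prop-2-enoic acid (p-coumaric acid)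
Product: 12 (E)-3-{4-[(tert-butyldimethylsilyl)oxy]phenyl}prop-2-enoic acid, via bis-silyl compound 11 (not isolated)
Conditions: t-BuMe2SiCl (2.3 equiv), imidazole, DMF, 23 °C; then THF–H2O–AcOH (4:1:1), 23 °C
Reagents that add atoms: tert-butylchlorodimethylsilane, CC(C)(C)[Si](C)(C)Cl
Why: Silylation of phenol and acid followed by selective hydrolysis of the labile silyl ester, which leaves the aryl silyl ether in place.

Step 6
Reactants: 9 bis-silyl ether diol; 12 silyl-protected coumaric acid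
Product: 14 (1R,4aS,6S,7R,8S,8aS)-4,4,8a-trimethyl-7,8-bis{[(triethylsilyl)oxy]methyl}decahydronaphthalene-1,6-diyl bis[(2E)-3-{4-[(tert-butyldimethylsilyl)oxy]phenyl}prop-2-enoate], via mixed anhydride 13 (not isolated)
Conditions: 12 (3 equiv), 2,4,6-trichlorobenzoyl chloride (3 equiv), Et3N, THF, 23 °C; then 9, DMAP (0.5 equiv), toluene, 60 °C
Reagents that add atoms: none
Why: Yamaguchi esterification acylates both secondary alcohols with retention, the C-1 ester being the one kept in the target and the C-7 ester serving as the leaving group for step 7.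

Step 7
Reactants: 14 bis-ester
Product: 16 (1R,4aS,8R,8aS)-7,8-diformyl-4,4,8a-trimethyl-1,2,3,4,4a,5,8,8a-octahydronaphthalen-1-yl (2E)-3-{4-[(tert-butyldimethylsilyl)oxy]phenyl}prop-2-enoate, via acyloxy dialdehyde 15 (not isolated)
Conditions: (COCl)2, DMSO, CH2Cl2, −78 → −40 °C; then Et3N, −78 → 0 °C
Reagents that add atoms: none
Why: Swern oxidation converts primary triethylsilyl ethers directly into aldehydes while the aryl silyl ether survives, and Et3N then expels the C-7 carboxylate β to the new C-12 aldehyde (E1cB) to give the 7-ene enal, with the C-9 centre from step 2 carried through unchanged at low temperature.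

Step 8
Reactants: 16 silyl-protected target
Product: 17 (1R,4aS,8R,8aS)-7,8-diformyl-4,4,8a-trimethyl-1,2,3,4,4a,5,8,8a-octahydronaphthalen-1-yl (2E)-3-(4-hydroxyphenyl)prop-2-enoate (CNP0187624.1)
Conditions: HF·pyridine, pyridine, THF, 0 °C
Reagents that add atoms: none
Why: Fluoride-mediated cleavage of the aryl silyl ether under buffered, non-basic conditions that leave the enal, the cinnamate and the epimerisable C-9 centre alone.

**Compound list**
1 | 2,4,4-trimethylcyclohex-2-en-1-one | CC1=CC(C)(C)CCC1=O | starting material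
2 | (1,3-dioxolan-2-ylmethyl)magnesium bromide | Br[Mg]CC1OCCO1 | starting material
3 | dimethyl but-2-ynedioate | COC(=O)C#CC(=O)OC | starting material
4 | bromomagnesium (3S)-3-(1,3-dioxolan-2-ylmethyl)-2,4,4-trimethylcyclohex-1-en-1-olate | CC1=C(O[Mg]Br)CCC(C)(C)[C@@H]1CC2OCCO2 | intermediate
5 | dimethyl (E)-2-[(1S,2S)-2-(1,3-dioxolan-2-ylmethyl)-1,3,3-trimethyl-6-oxocyclohexyl]but-2-enedioate | CC1(C)CCC(=O)[C@](C)(/C(C(=O)OC)=C\C(=O)OC)[C@H]1CC2OCCO2 | intermediate
6 | dimethyl (E)-2-[(1S,2S)-1,3,3-trimethyl-6-oxo-2-(2-oxoethyl)cyclohexyl]but-2-enedioate | CC1(C)CCC(=O)[C@](C)(/C(C(=O)OC)=C\C(=O)OC)[C@H]1CC=O | intermediate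
7 | dimethyl (1S,2S,4aS,8aS)-5,5,8a-trimethyl-3,8-dioxodecahydronaphthalene-1,2-dicarboxylate | CC1(C)CCC(=O)[C@]2(C)[C@@H](C(=O)OC)[C@H](C(=O)OC)C(=O)C[C@@H]12 | intermediate
8 | (1R,4aS,6S,7R,8S,8aS)-7,8-bis(hydroxymethyl)-4,4,8a-trimethyldecahydronaphthalene-1,6-diol | CC1(C)CC[C@@H](O)[C@]2(C)[C@@H](CO)[C@H](CO)[C@@H](O)C[C@@H]12 | intermediate
9 | (1R,4aS,6S,7R,8S,8aS)-4,4,8a-trimethyl-7,8-bis{[(triethylsilyl)oxy]methyl}decahydronaphthalene-1,6-diol | CC1(C)CC[C@@H](O)[C@]2(C)[C@@H](CO[Si](CC)(CC)CC)[C@H](CO[Si](CC)(CC)CC)[C@@H](O)C[C@@H]12 | intermediate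
10 | (E)-3-(4-hydroxyphenyl)prop-2-enoic acid | OC(=O)/C=C/c1ccc(O)cc1 | starting material
11 | tert-butyldimethylsilyl (E)-3-{4-[(tert-butyldimethylsilyl)oxy]phenyl}prop-2-enoate | CC(C)(C)[Si](C)(C)OC(=O)/C=C/c1ccc(O[Si](C)(C)C(C)(C)C)cc1 | intermediate
12 | (E)-3-{4-[(tert-butyldimethylsilyl)oxy]phenyl}prop-2-enoic acid | OC(=O)/C=C/c1ccc(O[Si](C)(C)C(C)(C)C)cc1 | intermediate
13 | (E)-3-{4-[(tert-butyldimethylsilyl)oxy]phenyl}prop-2-enoic 2,4,6-trichlorobenzoic anhydride | CC(C)(C)[Si](C)(C)Oc1ccc(/C=C/C(=O)OC(=O)c2c(Cl)cc(Cl)cc2Cl)cc1 | intermediate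
14 | (1R,4aS,6S,7R,8S,8aS)-4,4,8a-trimethyl-7,8-bis{[(triethylsilyl)oxy]methyl}decahydronaphthalene-1,6-diyl bis[(2E)-3-{4-[(tert-butyldimethylsilyl)oxy]phenyl}prop-2-enoate] | CC1(C)CC[C@@H](OC(=O)/C=C/c2ccc(O[Si](C)(C)C(C)(C)C)cc2)[C@]2(C)[C@@H](CO[Si](CC)(CC)CC)[C@H](CO[Si](CC)(CC)CC)[C@@H](OC(=O)/C=C/c3ccc(O[Si](C)(C)C(C)(C)C)cc3)C[C@@H]12 | intermediate
15 | (1R,4aS,6S,7S,8S,8aS)-7,8-diformyl-4,4,8a-trimethyldecahydronaphthalene-1,6-diyl bis[(2E)-3-{4-[(tert-butyldimethylsilyl)oxy]phenyl}prop-2-enoate] | CC1(C)CC[C@@H](OC(=O)/C=C/c2ccc(O[Si](C)(C)C(C)(C)C)cc2)[C@]2(C)[C@@H](C=O)[C@H](C=O)[C@@H](OC(=O)/C=C/c3ccc(O[Si](C)(C)C(C)(C)C)cc3)C[C@@H]12 | intermediate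
16 | (1R,4aS,8R,8aS)-7,8-diformyl-4,4,8a-trimethyl-1,2,3,4,4a,5,8,8a-octahydronaphthalen-1-yl (2E)-3-{4-[(tert-butyldimethylsilyl)oxy]phenyl}prop-2-enoate | CC1(C)CC[C@@H](OC(=O)/C=C/c2ccc(O[Si](C)(C)C(C)(C)C)cc2)[C@]2(C)[C@@H](C=O)C(C=O)=CC[C@@H]12 | intermediate
17 | (1R,4aS,8R,8aS)-7,8-diformyl-4,4,8a-trimethyl-1,2,3,4,4a,5,8,8a-octahydronaphthalen-1-yl (2E)-3-(4-hydroxyphenyl)prop-2-enoate | CC1(C)CC[C@@H](OC(=O)/C=C/c2ccc(O)cc2)[C@]2(C)[C@@H](C=O)C(C=O)=CC[C@@H]12 | target

**Step count and risk**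
Total step count: 8. Longest linear sequence: 7 (steps 1–4 and 6–8, from enone 1); step 5 is a one-step side branch.

Steps most likely to fail:

Step 1. Asymmetric conjugate addition to this hindered enone, and clean Michael trapping of the enolate by the alkyne, are both untested on this substrate. The fallback sets out from 1 and comes back at 6. A stoichiometric chiral acetaldehyde-enolate equivalent replaces the catalyst: trans-2-allyl-1,3-dimethyloctahydro-1H-1,3,2-benzodiazaphosphole 2-oxide F1 (single enantiomer, matched to the required C-5 configuration), made from trans-N,N′-dimethylcyclohexane-1,2-diamine and allylphosphonic dichloride with Et3N. It is deprotonated with n-BuLi in THF at −78 °C and adds to 1 through its γ-carbon; the resulting enolate is trapped with 3 as before, and acid quench gives dimethyl (E)-2-{(1S,2S)-2-[(E)-3-(trans-1,3-dimethyl-2-oxidooctahydro-1H-1,3,2-benzodiazaphosphol-2-yl)prop-2-en-1-yl]-1,3,3-trimethyl-6-oxocyclohexyl}but-2-enedioate F2. Ozonolysis of the vinylphosphonamide double bond (O3, CH2Cl2–MeOH, −78 °C; Me2S), which is far more electron-rich than the fumarate, then gives 6.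

Step 2. The Stetter ring closure runs in the endo mode onto a trisubstituted fumarate, and aldol or benzoin addition to the C-1 ketone may compete. The fallback sets out from 6 and comes back at 8. The same C-7–C-8 bond is made reductively: SmI2 (2.5 equiv) in THF–MeOH at −78 °C couples the aldehyde carbon to C-8 of the fumarate and gives dimethyl (1S,2S,3S,4aS,8aS)-3-hydroxy-5,5,8a-trimethyl-8-oxodecahydronaphthalene-1,2-dicarboxylate F3. The LiBH4 reduction of step 3 then converts F3 into 8; either C-7 epimer serves.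

Step 7. Oxidation of two silyl ethers and the β-elimination must both go to completion without epimerising C-9 of the dialdehyde. The fallback sets out from 7 and comes back at 16; it removes the C-7 oxygen before any aldehyde exists.
- The β-keto ester is converted (NaH, then PhNTf2, THF, 0 °C) into dimethyl (1R,4aS,8aS)-5,5,8a-trimethyl-8-oxo-3-{[(trifluoromethyl)sulfonyl]oxy}-1,4,4a,5,6,7,8,8a-octahydronaphthalene-1,2-dicarboxylate F4.
- Reduction with Pd(OAc)2, PPh3 and Et3SiH in DMF at 60 °C gives dimethyl (1R,4aS,8aS)-5,5,8a-trimethyl-8-oxo-1,4,4a,5,6,7,8,8a-octahydronaphthalene-1,2-dicarboxylate F5.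
- LiAlH4 in THF at −20 °C gives (1R,4aS,8S,8aS)-7,8-bis(hydroxymethyl)-4,4,8a-trimethyl-1,2,3,4,4a,5,8,8a-octahydronaphthalen-1-ol F6.
- Et3SiCl and imidazole give (1R,4aS,8S,8aS)-4,4,8a-trimethyl-7,8-bis{[(triethylsilyl)oxy]methyl}-1,2,3,4,4a,5,8,8a-octahydronaphthalen-1-ol F7.
- Yamaguchi esterification with 12 gives (1R,4aS,8S,8aS)-4,4,8a-trimethyl-7,8-bis{[(triethylsilyl)oxy]methyl}-1,2,3,4,4a,5,8,8a-octahydronaphthalen-1-yl (2E)-3-{4-[(tert-butyldimethylsilyl)oxy]phenyl}prop-2-enoate F8.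
- Swern oxidation of F8 as in step 7, kept at −78 °C after Et3N addition, gives 16.

Further compounds
F1 | step 1 | trans-2-allyl-1,3-dimethyloctahydro-1H-1,3,2-benzodiazaphosphole 2-oxide (the structures of F1 and F2 do not show the hand of the diamine unit) | C=CCP1(=O)N(C)C2CCCCC2N1C
F2 | step 1 | dimethyl (E)-2-{(1S,2S)-2-[(E)-3-(trans-1,3-dimethyl-2-oxidooctahydro-1H-1,3,2-benzodiazaphosphol-2-yl)prop-2-en-1-yl]-1,3,3-trimethyl-6-oxocyclohexyl}but-2-enedioate | CC1(C)CCC(=O)[C@](C)(/C(C(=O)OC)=C\C(=O)OC)[C@H]1C/C=C/P2(=O)N(C)C3CCCCC3N2C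
F3 | step 2 | dimethyl (1S,2S,3S,4aS,8aS)-3-hydroxy-5,5,8a-trimethyl-8-oxodecahydronaphthalene-1,2-dicarboxylate | CC1(C)CCC(=O)[C@]2(C)[C@@H](C(=O)OC)[C@H](C(=O)OC)[C@@H](O)C[C@@H]12
F4 | step 7 | dimethyl (1R,4aS,8aS)-5,5,8a-trimethyl-8-oxo-3-{[(trifluoromethyl)sulfonyl]oxy}-1,4,4a,5,6,7,8,8a-octahydronaphthalene-1,2-dicarboxylate | CC1(C)CCC(=O)[C@]2(C)[C@@H](C(=O)OC)C(C(=O)OC)=C(OS(=O)(=O)C(F)(F)F)C[C@@H]12
F5 | step 7 | dimethyl (1R,4aS,8aS)-5,5,8a-trimethyl-8-oxo-1,4,4a,5,6,7,8,8a-octahydronaphthalene-1,2-dicarboxylate | CC1(C)CCC(=O)[C@]2(C)[C@@H](C(=O)OC)C(C(=O)OC)=CC[C@@H]12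
F6 | step 7 | (1R,4aS,8S,8aS)-7,8-bis(hydroxymethyl)-4,4,8a-trimethyl-1,2,3,4,4a,5,8,8a-octahydronaphthalen-1-ol | CC1(C)CC[C@@H](O)[C@]2(C)[C@@H](CO)C(CO)=CC[C@@H]12
F7 | step 7 | (1R,4aS,8S,8aS)-4,4,8a-trimethyl-7,8-bis{[(triethylsilyl)oxy]methyl}-1,2,3,4,4a,5,8,8a-octahydronaphthalen-1-ol | CC1(C)CC[C@@H](O)[C@]2(C)[C@@H](CO[Si](CC)(CC)CC)C(CO[Si](CC)(CC)CC)=CC[C@@H]12
F8 | step 7 | (1R,4aS,8S,8aS)-4,4,8a-trimethyl-7,8-bis{[(triethylsilyl)oxy]methyl}-1,2,3,4,4a,5,8,8a-octahydronaphthalen-1-yl (2E)-3-{4-[(tert-butyldimethylsilyl)oxy]phenyl}prop-2-enoate | CC1(C)CC[C@@H](OC(=O)/C=C/c3ccc(O[Si](C)(C)C(C)(C)C)cc3)[C@]2(C)[C@@H](CO[Si](CC)(CC)CC)C(CO[Si](CC)(CC)CC)=CC[C@@H]12
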